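## Structural features

1. The target is a flavanone. A phloroglucinol-type ring A (C4a, C5, C6, C7, C8, C8a) is fused through C4a=C8a to the dihydropyranone ring C (O1, C2, C3, C4=O), and C2 carries ring B (C1'–C6').
2. Ring A is pentasubstituted. It has free OH groups at C5 (chelated to C4=O) and C7, a prenyl group at C8 wedged between C7-OH and C8a-O1, and only C6 bears H.
3. Ring B is 1',3',4',5'-tetrasubstituted. O4' belongs to a 2,2-dimethyl-2H-pyran (ring D) fused at C3'–C4', and C5' carries the second prenyl group.
4. C2 (S) is the only stereocentre and has no neighbour to relay from. It is labile in two ways: E1cB opening at C3-H (retro-oxa-Michael to the chalcone), and ionisation of the C2–O1 bond assisted by the para oxygen O4'.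
5. The fragile groups are the two trisubstituted prenyl alkenes (acid closes the C8 prenyl onto C7-OH), the styrene-like C=C of ring D (sensitive to acid, oxidants and H2), and the free phenols.
6. The real difficulty is a combined one. The C8/C6 regiochemistry of a crowded ring A must be fixed while C2 is kept intact, without phenol protecting groups whose removal would need acid or hydrogenolysis.
7. The key step exploits the fact that C4a=C8a is also the push–pull enol-ether C=C of a 2,3-dihydro-4H-pyran-4-one. In addition, C5–C6–C7–C8 with its prenyl group has exactly the oxidation pattern and polarity of a γ-prenylated acetoacetate (C8 nucleophilic, C5 electrophilic).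
8. In one sentence: ring A is made last, by a Diels–Alder/sulfoxide-elimination benzannulation of a prenylated acetoacetate-derived bis(silyloxy)diene onto the enol-ether double bond of an enantiopure 2-aryl-5-sulfinyl-2,3-dihydropyran-4-one.

## Logic of the disconnections

**24 ⇒ 15 + 21 (step 11).**
- Bonds cut: C4a–C5 and C8–C8a of ring A. A C4a–S bond that is absent from the target is put back.
- Reason: the cut follows the polarity alternation of ring A, and the prenyl group travels on the carbon that must bond to C8a, so the C8/C6 question disappears.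
- Gain: a pentasubstituted arene with two free phenols falls apart into a monocyclic heterocycle and an acyclic C4 unit, and no phenol protection is needed.
- Demand: the forward step must beat the low dienophilicity of a push–pull alkene, reach the aromatic oxidation level without an oxidant, and keep O1 on C8a. The sulfinyl group serves all three needs as activator, blocker of C4a–H and internal leaving group.

**15 ⇒ 13 (step 7).**
- Bonds cut: O1–C8a and C4a=C8a, which removes C8a as a one-carbon unit at the formate level.
- Reason: C4a is an active methylene between C4=O and S=O, and O1 is already in place on C2.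
- Gain: ring C is opened to a chain in which the C2–O bond, and with it the stereocentre, is never touched.
- Demand: condensation and closure must proceed without dehydrating the β-hydroxy ketone.

**13 ⇒ 10 + 11 (step 6).**
- Bond cut: C4–C4a.
- Reason: this is an acyl substitution by an α-sulfinyl carbanion, which delivers C4a and sulfur together and uses no electrophilic sulfur reagent or oxidant near three alkenes.
- Gain: an enantiopure commercial C1–S unit is used, and it turns any enantiomeric leakage at C2 into a separable diastereomeric impurity.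
- Demand: addition must outrun enolisation and retro-aldol cleavage.

**10 ⇒ 5 + 8 (step 5).**
- Bond cut: C2–C3.
- Reason: this is the only bond whose formation creates C2 irreversibly, at a stage where no phenol or enone can reopen it.
- Gain: the precursors are an achiral aldehyde and an acetate equivalent.
- Demand: high Si-face selectivity is needed on an electron-rich aromatic aldehyde under a Lewis acid mild enough for the alkenes.

**8 ⇒ 6 (step 4).**
- Bond cut: O–Si.
- Reason and gain: it leads back to a commercial thioester.
- Demand: silylation must occur on oxygen, not carbon.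

**5 ⇒ 4 ⇒ 2 ⇒ 1 (steps 3, 2, 1).**
- Bonds cut, in turn: C5'–CH2 of the prenyl group, the C3'–C(vinyl) bond of ring D, and O4'–CMe2.
- Reason: a bromine at C5' blocks one ortho position during the sigmatropic ring-D formation and then becomes the handle for the prenyl group.
- Gain: a commercial trisubstituted benzene.
- Demand: the coupling must be linear-selective for the allyl unit.

**21 ⇒ 19 ⇒ 18 ⇒ 16 (steps 10, 9, 8).**
- Bonds cut: the two O–Si bonds and then C8–CH2 of the prenyl group.
- Reason: at the acetoacetate stage C8 is the terminal carbanion of a dianion, so prenylation is regiospecific.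
- Gain: two commodity chemicals.
- Demand: the diene must be made and handled under anhydrous, neutral conditions.

## Other disconnections considered

**Alternative 1:** (the first that comes to mind) The cut is O1–C2, followed by Cα–Cβ.
- Forward key step: Claisen–Schmidt condensation of 5 gives the 2',4',6'-trihydroxy-3'-prenylchalcone A1, and oxa-Michael closure forms ring C.
- A1 has two non-equivalent ortho hydroxyls. Closure through the less hindered one places the prenyl group at C6, so differential protection of ring A is unavoidable.
- The ring closure is reversible, so the equilibrium that creates C2 also scrambles it. The β-carbon is deactivated by O4', which works against catalytic asymmetric versions unless an extra activating group is added at Cα.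
- The hard part, pentasubstituted ring A, is only moved into the ketone partner. The final acidic deprotection then meets an ortho-prenylphenol.

**Alternative 2:** The cut is C2–C1'.
- Forward key step: enantioselective 1,4-addition of boronic acid A3 to 5,7-bis(methoxymethoxy)-8-prenylchromone A2 (Pd(II)/pyridine-oxazoline or Rh(I)/chiral diene).
- C2 would be set irreversibly and catalytically, which is a real merit.
- However, A2 needs the complete, regiodefined and protected ring A beforehand, and its C2 is flanked by the 8-prenyl group and deactivated by three ring oxygens.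
- A cationic Pd(II) centre also meets three coordinating alkenes, and the electron-rich A3 is prone to protodeboronation.
- Two phenol protecting groups must still come off in acid at the end. The plan is longer and leaves the C8/C6 problem unsolved.

**Alternative 3:** The cut is C8–CH2(prenyl).
- Forward key step: a Claisen–Cope relay (O5 → C6 → C8) of the (2S)-7-acetoxy-5-prenyloxyflavanone A4.
- The regiochemistry depends on the second [3,3] shift outrunning tautomerisation of the C6 dienone, so reverse-prenylation at C6 competes.
- A4 requires selective alkylation of the chelated 5-OH and an already enantiopure flavanone, so the C2 problem is untouched.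
- Prolonged heating or Lewis acid on a 4'-oxygenated flavanone invites opening of ring C.
- The protecting-group steps make this plan longer than the chosen one.

Key step: step 11

Assumption: the (S)-BINOL–Ti(IV) catalyst is taken to direct the silyl ketene thioacetal to the Si face of 5, the sense usual for this catalyst family with aromatic aldehydes. Should the sense be opposite, (R)-BINOL is used and nothing else changes.

## Steps

Step 1
Reactants: 1 3-bromo-4-hydroxybenzaldehyde
Product: 2 3-bromo-4-[(2-methylbut-3-yn-2-yl)oxy]benzaldehyde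
Conditions: 3-chloro-3-methylbut-1-yne, K2CO3, KI (cat.), CuI (cat.), DMF, 65 °C
Reagents that add atoms: 3-chloro-3-methylbut-1-yne, C#CC(C)(C)Cl
Why: Copper-assisted Williamson-type O-alkylation of a phenoxide with a tertiary propargylic chloride is the standard entry to aryl 1,1-dimethylpropargyl ethers. The aldehyde and the aryl bromide are inert under these conditions.

Step 2
Reactants: 2 3-bromo-4-[(2-methylbut-3-yn-2-yl)oxy]benzaldehyde
Product: 4 8-bromo-2,2-dimethyl-2H-chromene-6-carbaldehyde, via allenylphenol 3 (not isolated)
Conditions: PhNEt2, 190 °C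
Reagents that add atoms: none
Why: An aromatic propargyl Claisen rearrangement gives 3 after tautomerisation, and a 1,5-H shift and oxa-6π electrocyclisation then close ring D. The bromine blocks the other ortho carbon, so only one regioisomer is possible.

Step 3
Reactants: 4 8-bromo-2,2-dimethyl-2H-chromene-6-carbaldehyde
Product: 5 2,2-dimethyl-8-(3-methylbut-2-en-1-yl)-2H-chromene-6-carbaldehyde
Conditions: tributyl(3-methylbut-2-en-1-yl)stannane, Pd(PPh3)4 (5 mol %), DMF, 100 °C
Reagents that add atoms: tributyl(3-methylbut-2-en-1-yl)stannane, CCCC[Sn](CCCC)(CCCC)CC=C(C)C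
Why: In this Stille coupling, bond formation at the unsubstituted allyl terminus should give the linear prenyl group. The neutral conditions spare the aldehyde and the chromene.

Step 4
Reactants: 6 S-tert-butyl ethanethioate
Product: 8 tert-butyl 1-(trimethylsilyloxy)ethenyl sulfide, via lithium enolate 7 (not isolated)
Conditions: LDA, THF, −78 °C; TMSCl, −78 °C → rt
Reagents that add atoms: chlorotrimethylsilane, C[Si](C)(C)Cl
Why: Kinetic enolisation is followed by O-silylation. Thioester enolates silylate cleanly on oxygen, which gives the silyl ketene thioacetal.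

Step 5
Reactants: 5 2,2-dimethyl-8-(3-methylbut-2-en-1-yl)-2H-chromene-6-carbaldehyde; 8 tert-butyl 1-(trimethylsilyloxy)ethenyl sulfide
Product: 10 S-tert-butyl (3S)-3-[2,2-dimethyl-8-(3-methylbut-2-en-1-yl)-2H-chromen-6-yl]-3-hydroxypropanethioate, via silyl ether 9 (not isolated)
Conditions: (S)-BINOL (20 mol %), Ti(OiPr)4 (20 mol %), 4 Å MS, Et2O, −20 °C; then citric acid, MeOH–H2O, 0 °C
Reagents that add atoms: none
Why: This is a catalytic enantioselective Mukaiyama acetate aldol addition. The aldehyde bound in the BINOL–titanium pocket is attacked through an open transition state on its Si face, which sets the future C2 as S. The Lewis acid is mild enough for the prenyl and chromene alkenes, and the weak acid work-up removes only the O-TMS group.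

Step 6
Reactants: 10 S-tert-butyl (3S)-3-[2,2-dimethyl-8-(3-methylbut-2-en-1-yl)-2H-chromen-6-yl]-3-hydroxypropanethioate; 11 (R)-methyl 4-methylphenyl sulfoxide
Product: 13 (4S)-4-[2,2-dimethyl-8-(3-methylbut-2-en-1-yl)-2H-chromen-6-yl]-4-hydroxy-1-[(R)-(4-methylphenyl)sulfinyl]butan-2-one, via lithiated sulfoxide 12 (not isolated)
Conditions: 11 (3.3 equiv), LDA (3.2 equiv), THF, −78 °C; add 10, −78 → −40 °C; AcOH quench
Reagents that add atoms: none
Why: Claisen-type acylation of an α-lithio sulfoxide is the classical β-keto sulfoxide synthesis. One equivalent takes the hydroxyl proton, one adds, and one deprotonates the product, which shields the ketone from a second addition and from retro-aldol cleavage. Sulfur and C4 are untouched, and any enantiomeric leakage from step 5 becomes a diastereomeric impurity that can be removed here.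

Step 7
Reactants: 13 (4S)-4-[2,2-dimethyl-8-(3-methylbut-2-en-1-yl)-2H-chromen-6-yl]-4-hydroxy-1-[(R)-(4-methylphenyl)sulfinyl]butan-2-one
Product: 15 (2S)-2-[2,2-dimethyl-8-(3-methylbut-2-en-1-yl)-2H-chromen-6-yl]-5-[(S)-(4-methylphenyl)sulfinyl]-2,3-dihydro-4H-pyran-4-one, via enaminone 14 (not isolated)
Conditions: Me2NCH(OMe)2 (1.3 equiv), toluene, rt; then AcOH (2 equiv), rt
Reagents that add atoms: N,N-dimethylformamide dimethyl acetal, COC(OC)N(C)C
Why: Amide-acetal condensation on the active methylene is followed by 6-endo-trig addition–elimination of the hydroxyl on the push–pull alkene, the known dihydropyranone synthesis from δ-hydroxy-β-dicarbonyl compounds. The C2–O bond is never broken, so S is retained, and AcOH traps the liberated amine so that the closure is not reversed. The geometry at sulfur is unchanged, and its descriptor becomes S only because the vinylic carbon outranks the tolyl carbon.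

Step 8
Reactants: 16 methyl acetoacetate
Product: 18 methyl 7-methyl-3-oxooct-6-enoate, via dilithium dianion 17 (not isolated)
Conditions: LDA (2.1 equiv), THF, 0 °C; 1-bromo-3-methylbut-2-ene (1.0 equiv), 0 °C; AcOH quench
Reagents that add atoms: 1-bromo-3-methylbut-2-ene, CC(C)=CCBr
Why: In this γ-alkylation of the acetoacetate dianion, only the terminal, more basic carbanion reacts with the allylic bromide (SN2). This fixes the prenyl group on the future C8.

Step 9
Reactants: 18 methyl 7-methyl-3-oxooct-6-enoate
Product: 19 methyl 7-methyl-3-(trimethylsilyloxy)octa-2,6-dienoate (E/Z mixture at C2=C3)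
Conditions: TMSCl, Et3N, toluene, rt
Reagents that add atoms: chlorotrimethylsilane, C[Si](C)(C)Cl
Why: Soft enolisation and O-silylation of a β-keto ester is the first stage of the standard bis(silyloxy)diene preparation. Both alkene isomers converge in step 10.

Step 10
Reactants: 19 methyl 7-methyl-3-(trimethylsilyloxy)octa-2,6-dienoate
Product: 21 (3Z)-1-methoxy-7-methyl-1,3-bis(trimethylsilyloxy)octa-1,3,6-triene (ketene acetal C1=C2 geometry immaterial), via lithium dienolate 20 (not isolated)
Conditions: LDA, THF, −78 °C; TMSCl, −78 °C → rt; filtration under argon, used directly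
Reagents that add atoms: chlorotrimethylsilane, C[Si](C)(C)Cl
Why: γ-Deprotonation of the silyloxy enoate gives the extended dienolate, which silylates on the ester oxygen. The chain should prefer the 3Z geometry (alkyl trans to C2), which can reach the s-cis conformation.

Step 11
Reactants: 15 (2S)-2-[2,2-dimethyl-8-(3-methylbut-2-en-1-yl)-2H-chromen-6-yl]-5-[(S)-(4-methylphenyl)sulfinyl]-2,3-dihydro-4H-pyran-4-one; 21 (3Z)-1-methoxy-7-methyl-1,3-bis(trimethylsilyloxy)octa-1,3,6-triene
Product: 24 maackiaflavanone B, via cycloadduct 22 (not isolated), via bis-silyl ether 23 (not isolated)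
Conditions: 21 (2.5 equiv), toluene, 25 → 70 °C; then 5% aq. citric acid, THF, rt
Reagents that add atoms: none
Why: Proposed new method: a polarity-matched [4+2] cycloaddition of the 1,1,3-trioxygenated diene 21 across C4a=C8a of 15 is followed in the same flask by sulfoxide syn-elimination and loss of methanol; the closest known reaction type is the tandem Diels–Alder/sulfenic acid (or HX) elimination/aromatisation of vinylketene acetals with 2-sulfinyl- and 2-haloquinones and of oxygenated dienes with 2-sulfinyl enones, which has not been shown on a 5-sulfinyl-2,3-dihydropyran-4-one. The three oxygen donors make C4 of 21 (future C8) its nucleophilic terminus, and the ketone and the sulfinyl group, both on C4a, make C8a the only electrophilic carbon of 15, so C8–C8a bonding leads and C4a–C5 bonding follows, concertedly or as Mukaiyama–Michael addition and 6-(enolexo)-exo-trig closure on the silyloxycarbenium ion. Ring A therefore closes as a six-membered carbocycle by intermolecular [4+2] annulation with the prenyl-bearing carbon next to C8a, and a 6-prenyl isomer cannot form. Suprafacial addition places the sulfinyl group on C4a and H-8a cis in 22, which is the geometry of the five-centre syn-elimination, and H-8a is the only β-hydrogen available. Until that elimination C4a is quaternary, so no enolate can arise next to C8a and expel O1, the aromatisation path that an unsubstituted dihydropyranone adduct would be expected to take. The 1,4-cyclohexadiene so formed holds a C5 ketal and a doubly allylic H-8, loses methanol to give 23, and mild aqueous acid frees both phenols. The stereocentres created at C4a, C5, C8 and C8a are all erased, so facial, endo/exo and diene-geometry selectivity are not needed, whereas C2 is a spectator whose bonds are untouched in a neutral, aprotic medium that offers neither the E1cB nor the ionisation route to racemisation. The selectivity needed is chemoselectivity for C4a=C8a over the two prenyl and the chromene alkenes, secured because these are electron-rich and do not react with an electron-rich diene, whose excess also silylates the sulfenic acid.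

## Compound list

1 | 3-bromo-4-hydroxybenzaldehyde | O=Cc1ccc(O)c(Br)c1 | starting material
2 | 3-bromo-4-[(2-methylbut-3-yn-2-yl)oxy]benzaldehyde | O=Cc1ccc(OC(C)(C)C#C)c(Br)c1 | intermediate
3 | 3-bromo-4-hydroxy-5-(3-methylbuta-1,2-dien-1-yl)benzaldehyde (not isolated) | O=Cc1cc(Br)c(O)c(C=C=C(C)C)c1 | intermediate
4 | 8-bromo-2,2-dimethyl-2H-chromene-6-carbaldehyde | O=Cc1cc(Br)c2OC(C)(C)C=Cc2c1 | intermediate
5 | 2,2-dimethyl-8-(3-methylbut-2-en-1-yl)-2H-chromene-6-carbaldehyde | O=Cc1cc(CC=C(C)C)c2OC(C)(C)C=Cc2c1 | intermediate
6 | S-tert-butyl ethanethioate | CC(=O)SC(C)(C)C | starting material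
7 | lithium enolate of 6 (not isolated) | [Li]OC(=C)SC(C)(C)C | intermediate
8 | tert-butyl 1-(trimethylsilyloxy)ethenyl sulfide | C=C(O[Si](C)(C)C)SC(C)(C)C | intermediate
9 | S-tert-butyl (3S)-3-[2,2-dimethyl-8-(3-methylbut-2-en-1-yl)-2H-chromen-6-yl]-3-(trimethylsilyloxy)propanethioate (not isolated) | C[Si](C)(C)O[C@@H](CC(=O)SC(C)(C)C)c1cc(CC=C(C)C)c2OC(C)(C)C=Cc2c1 | intermediate
10 | S-tert-butyl (3S)-3-[2,2-dimethyl-8-(3-methylbut-2-en-1-yl)-2H-chromen-6-yl]-3-hydroxypropanethioate | O[C@@H](CC(=O)SC(C)(C)C)c1cc(CC=C(C)C)c2OC(C)(C)C=Cc2c1 | intermediate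
11 | (R)-methyl 4-methylphenyl sulfoxide | C[S@@](=O)c1ccc(C)cc1 | starting material
12 | (R)-[(4-methylphenyl)sulfinyl]methyllithium (not isolated) | [Li]C[S@@](=O)c1ccc(C)cc1 | intermediate
13 | (4S)-4-[2,2-dimethyl-8-(3-methylbut-2-en-1-yl)-2H-chromen-6-yl]-4-hydroxy-1-[(R)-(4-methylphenyl)sulfinyl]butan-2-one | O[C@@H](CC(=O)C[S@@](=O)c1ccc(C)cc1)c1cc(CC=C(C)C)c2OC(C)(C)C=Cc2c1 | intermediate
14 | (4S)-1-(dimethylamino)methylidene derivative of 13, sulfur geometry as in 13, E/Z immaterial (not isolated) | O[C@@H](CC(=O)C(=CN(C)C)[S@@](=O)c1ccc(C)cc1)c1cc(CC=C(C)C)c2OC(C)(C)C=Cc2c1 | intermediate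
15 | (2S)-2-[2,2-dimethyl-8-(3-methylbut-2-en-1-yl)-2H-chromen-6-yl]-5-[(S)-(4-methylphenyl)sulfinyl]-2,3-dihydro-4H-pyran-4-one | CC(C)=CCc1cc([C@@H]2CC(=O)C([S@@](=O)c3ccc(C)cc3)=CO2)cc2c1OC(C)(C)C=C2 | intermediate
16 | methyl acetoacetate | COC(=O)CC(C)=O | starting material
17 | dilithium dianion of 16 (not isolated) | C=C(O[Li])C=C(O[Li])OC | intermediate
18 | methyl 7-methyl-3-oxooct-6-enoate | COC(=O)CC(=O)CCC=C(C)C | intermediate
19 | methyl 7-methyl-3-(trimethylsilyloxy)octa-2,6-dienoate (E/Z mixture at C2=C3) | COC(=O)C=C(O[Si](C)(C)C)CCC=C(C)C | intermediate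
20 | lithium dienolate of 19, 3Z (not isolated) | COC(O[Li])=C/C(O[Si](C)(C)C)=C/CC=C(C)C | intermediate
21 | (3Z)-1-methoxy-7-methyl-1,3-bis(trimethylsilyloxy)octa-1,3,6-triene (C1=C2 geometry immaterial) | COC(O[Si](C)(C)C)=C/C(O[Si](C)(C)C)=C/CC=C(C)C | intermediate
22 | (2S)-2-aryl-5-methoxy-8-(3-methylbut-2-en-1-yl)-4a-[(4-methylphenyl)sulfinyl]-5,7-bis(trimethylsilyloxy)-2,3,4a,5,8,8a-hexahydro-4H-chromen-4-one; sulfinyl and H-8a cis; mixture at C4a/C5/C8/C8a, all isomers converge (not isolated) | CC(C)=CCc1cc([C@@H]2CC(=O)C3([S@@](=O)c4ccc(C)cc4)C(OC)(O[Si](C)(C)C)C=C(O[Si](C)(C)C)C(CC=C(C)C)C3O2)cc2c1OC(C)(C)C=C2 | intermediate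
23 | 5,7-bis-O-(trimethylsilyl) ether of 24 (not isolated) | CC(C)=CCc1cc([C@@H]2CC(=O)c3c(O[Si](C)(C)C)cc(O[Si](C)(C)C)c(CC=C(C)C)c3O2)cc2c1OC(C)(C)C=C2 | intermediate
24 | maackiaflavanone B, (2S)-2-[2,2-dimethyl-8-(3-methylbut-2-en-1-yl)-2H-chromen-6-yl]-5,7-dihydroxy-8-(3-methylbut-2-en-1-yl)-2,3-dihydro-4H-chromen-4-one | CC(C)=CCc1cc([C@@H]2CC(=O)c3c(O)cc(O)c(CC=C(C)C)c3O2)cc2c1OC(C)(C)C=C2 | target

## Step count and least certain steps

Total step count: 11. Longest linear sequence: 7 (steps 1, 2, 3, 5, 6, 7, 11).

**Step 11 (key step, bears the label).** Four processes are most likely to interfere.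
- The C=C still carries the O1 donor, so its dienophilicity may be too low.
- The reaction may arrest at the Michael stage with silyl transfer. O1 would then be expelled and ring C opened as soon as an enolate is released.
- The silyl ketene acetal may activate the sulfoxide in a silicon-induced Pummerer-type reaction.
- The C5 ketal may ionise with loss of silanol instead of methanol, which would leave O5 methylated.

The fallback uses known chemistry only. It sets out from 5 and comes back at 24. 2,4,6-Trihydroxyacetophenone is C-prenylated (1-bromo-3-methylbut-2-ene, aq. KOH) to 1-[2,4,6-trihydroxy-3-(3-methylbut-2-en-1-yl)phenyl]ethanone F1. The 4-OH and the less hindered 6-OH are then protected (MOMCl, iPr2NEt) to give 1-[2-hydroxy-4,6-bis(methoxymethoxy)-3-(3-methylbut-2-en-1-yl)phenyl]ethanone F2. Claisen–Schmidt condensation with 5 (KOH, EtOH) gives the bis-MOM 2'-hydroxychalcone F3, and NaOAc in refluxing EtOH closes it to the racemic bis-MOM flavanone F4. Kinetic resolution by transfer hydrogenation (Ru/(R,R)-TsDPEN, HCO2H/Et3N) should leave the (2S)-bis-MOM flavanone F5 and reduce its antipode to the (2R,4R)-bis-MOM flavan-4-ol F6. After separation, HCl/MeOH converts F5 into 24.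

**Step 7.** Three processes threaten this step. The liberated dimethylamine may reverse the ring closure. The electron-rich β-hydroxy ketone may dehydrate by E1cB. Base may also open ring C at C3-H, because O1 is a very good leaving group in 15, and this would erode the configuration at C2.

The fallback sets out from 5 and comes back at 15. A catalytic enantioselective hetero-Diels–Alder reaction of 5 with 1-methoxy-3-(trimethylsilyloxy)buta-1,3-diene (BINOL–Ti(IV), mild acid work-up) gives the (2S)-2-aryl-2,3-dihydro-4H-pyran-4-one F11. I2/pyridine gives the 5-iodo dihydropyranone F12, and Cu- or Pd-catalysed C–S coupling with 4-methylbenzenethiol (K2CO3) gives the 5-(4-methylphenylsulfanyl) dihydropyranone F13. NaIO4 then oxidises F13 to 15 together with its sulfur epimer F14. Both serve in step 11 because sulfur is lost there.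

**Step 6.** The carbanion may enolise the thioester instead of adding to it. The lithium alkoxide may also undergo retro-aldol cleavage, which would lower the enantiomeric purity.

The fallback sets out from 5 and 11 and comes back at 13. Compound 11 is acylated with ethyl acetate (LDA) to (R)-1-[(4-methylphenyl)sulfinyl]propan-2-one F9. Its dianion (LDA, 2 equiv) adds through the terminal carbon to 5 and gives 13 together with the (4R)-epimeric hydroxy keto sulfoxide F10. The enantiopure sulfoxide makes the two separable by chromatography or crystallisation.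

**Step 5.** Turnover may be slow and the uncatalysed silyl-transfer background may compete with an electron-rich aldehyde, which would lower the facial selectivity.

The fallback sets out from 5 and comes back at 13. SnCl2-catalysed homologation of 5 with ethyl diazoacetate (Roskamp reaction) gives the ethyl 3-aryl-3-oxopropanoate F7. Transfer hydrogenation with Ru/(S,S)-TsDPEN (HCO2H/Et3N), which spares the alkenes, should give the ethyl (3S)-3-aryl-3-hydroxypropanoate F8. F8 is then treated with 12 under the conditions of step 6 to give 13.

## Further compounds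

F1 | step 11 | 1-[2,4,6-trihydroxy-3-(3-methylbut-2-en-1-yl)phenyl]ethanone | CC(=O)c1c(O)cc(O)c(CC=C(C)C)c1O
F2 | step 11 | 1-[2-hydroxy-4,6-bis(methoxymethoxy)-3-(3-methylbut-2-en-1-yl)phenyl]ethanone | CC(=O)c1c(OCOC)cc(OCOC)c(CC=C(C)C)c1O
F3 | step 11 | (E)-3-[2,2-dimethyl-8-(3-methylbut-2-en-1-yl)-2H-chromen-6-yl]-1-[2-hydroxy-4,6-bis(methoxymethoxy)-3-(3-methylbut-2-en-1-yl)phenyl]prop-2-en-1-one | COCOc1cc(OCOC)c(C(=O)/C=C/c2cc(CC=C(C)C)c3OC(C)(C)C=Cc3c2)c(O)c1CC=C(C)C
F4 | step 11 | racemic 5,7-bis-O-(methoxymethyl) ether of 24 | CC(C)=CCc1cc(C2CC(=O)c3c(OCOC)cc(OCOC)c(CC=C(C)C)c3O2)cc2c1OC(C)(C)C=C2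
F5 | step 11 | (2S)-5,7-bis-O-(methoxymethyl) ether of 24 | CC(C)=CCc1cc([C@@H]2CC(=O)c3c(OCOC)cc(OCOC)c(CC=C(C)C)c3O2)cc2c1OC(C)(C)C=C2
F6 | step 11 | (2R,4R)-cis-flavan-4-ol from the (2R)-enantiomer of F4 | CC(C)=CCc1cc([C@H]2C[C@@H](O)c3c(OCOC)cc(OCOC)c(CC=C(C)C)c3O2)cc2c1OC(C)(C)C=C2
F7 | step 5 | ethyl 3-[2,2-dimethyl-8-(3-methylbut-2-en-1-yl)-2H-chromen-6-yl]-3-oxopropanoate | CCOC(=O)CC(=O)c1cc(CC=C(C)C)c2OC(C)(C)C=Cc2c1
F8 | step 5 | ethyl (3S)-3-[2,2-dimethyl-8-(3-methylbut-2-en-1-yl)-2H-chromen-6-yl]-3-hydroxypropanoate | O[C@@H](CC(=O)OCC)c1cc(CC=C(C)C)c2OC(C)(C)C=Cc2c1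
F9 | step 6 | (R)-1-[(4-methylphenyl)sulfinyl]propan-2-one | CC(=O)C[S@@](=O)c1ccc(C)cc1
F10 | step 6 | (4R)-epimer of 13 | O[C@H](CC(=O)C[S@@](=O)c1ccc(C)cc1)c1cc(CC=C(C)C)c2OC(C)(C)C=Cc2c1
F11 | step 7 | (2S)-2-[2,2-dimethyl-8-(3-methylbut-2-en-1-yl)-2H-chromen-6-yl]-2,3-dihydro-4H-pyran-4-one | CC(C)=CCc1cc([C@@H]2CC(=O)C=CO2)cc2c1OC(C)(C)C=C2
F12 | step 7 | (2S)-5-iodo derivative of F11 | CC(C)=CCc1cc([C@@H]2CC(=O)C(I)=CO2)cc2c1OC(C)(C)C=C2
F13 | step 7 | (2S)-5-[(4-methylphenyl)sulfanyl] derivative of F11 | CC(C)=CCc1cc([C@@H]2CC(=O)C(Sc3ccc(C)cc3)=CO2)cc2c1OC(C)(C)C=C2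
F14 | step 7 | sulfur epimer of 15 | CC(C)=CCc1cc([C@@H]2CC(=O)C([S@](=O)c3ccc(C)cc3)=CO2)cc2c1OC(C)(C)C=C2
A1 | alternative 1 | (E)-3-[2,2-dimethyl-8-(3-methylbut-2-en-1-yl)-2H-chromen-6-yl]-1-[2,4,6-trihydroxy-3-(3-methylbut-2-en-1-yl)phenyl]prop-2-en-1-one | Oc1cc(O)c(C(=O)/C=C/c2cc(CC=C(C)C)c3OC(C)(C)C=Cc3c2)c(O)c1CC=C(C)C
A2 | alternative 2 | 5,7-bis(methoxymethoxy)-8-(3-methylbut-2-en-1-yl)-4H-chromen-4-one | O=c1ccoc2c(CC=C(C)C)c(OCOC)cc(OCOC)c12
A3 | alternative 2 | [2,2-dimethyl-8-(3-methylbut-2-en-1-yl)-2H-chromen-6-yl]boronic acid | OB(O)c1cc(CC=C(C)C)c2OC(C)(C)C=Cc2c1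
A4 | alternative 3 | (2S)-2-[2,2-dimethyl-8-(3-methylbut-2-en-1-yl)-2H-chromen-6-yl]-5-[(3-methylbut-2-en-1-yl)oxy]-4-oxo-3,4-dihydro-2H-chromen-7-yl acetate | CC(C)=CCc1cc([C@@H]2CC(=O)c3c(OCC=C(C)C)cc(OC(C)=O)cc3O2)cc2c1OC(C)(C)C=C2
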